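**Retrosynthetic overview**

1. The route rests on the benzene ring of the benzoxazole: C1' (bonded to C11), C2'–OH, C3'–OMe, C4'–H, C5'–N and C6'–O, with the C3' and C6' oxygens para. This is the pattern of a 1,4-benzoquinone, made on the finished decalin by thermal ring expansion of a squarate-derived 4-alkynylcyclobutenone.
2. The oxazole is closed last: C5'–N by CuI-catalysed amidation of an aryl iodide (from ipso-iododesilylation), O–C closure by cyclodehydration onto C6'–OH. C3'–OMe comes from methylation of the less hindered hydroquinone hydroxyl, C2'–OH from final BCl3 cleavage of the isopropyl ether.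
3. The cyclobutenone comes from LiC≡CSiMe3 and a 3-alkyl-4-isopropoxycyclobutenedione, itself from diisopropyl squarate and the C11 neopentyllithium (from the C11 iodide).
4. The cis-decalin iodide: ring B by Diels–Alder reaction of tiglaldehyde with an (R)-silyloxy vinylcyclohexene (sets C8, C9, C10); C5 methyl by reductive methylation of the C4 enone (cis fusion); C4 methyl and C3=C4 by enol triflate cross-coupling.
5. Ring order: ring A (from cyclohexenone), ring B (cycloaddition), benzene ring (from the purchased four-membered ring), oxazole ring.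

Key step: step 17

Numbering used below: decalin atoms C1–C10 and C11 (the CH2 on C9) follow terpenoid numbering, with methyls on C4, C5, C8, C9; "DecCH2" stands for [(1R,2S,4aR,8aS)-1,2,4a,5-tetramethyl-1,2,3,4,4a,7,8,8a-octahydronaphthalen-1-yl]methyl.

**Route**

Step 1
Reactants: 1 cyclohex-2-en-1-one
Product: 2 2-iodocyclohex-2-en-1-one
Conditions: I2, pyridine, CH2Cl2, 0 °C → rt
Reagents that add atoms: iodine, II
Why: α-Iodination of the enone by conjugate addition of pyridine, iodination of the resulting enolate and elimination (addition–elimination of the Baylis–Hillman type), a standard entry to 2-iodoenones.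

Step 2
Reactants: 2 2-iodocyclohex-2-en-1-one
Product: 3 (1R)-2-iodocyclohex-2-en-1-ol
Conditions: (S)-Me-CBS oxazaborolidine (C18H20BNO, 10 mol %), BH3·SMe2, THF, −20 °C
Reagents that add atoms: none
Why: Corey–Bakshi–Shibata reduction, in which the iodoalkenyl carbon acts as the large substituent so that the (S)-catalyst should deliver hydride to one carbonyl face and set C4 as (R); this centre later steers the cycloaddition and is then oxidised away.

Step 3
Reactants: 3 (1R)-2-iodocyclohex-2-en-1-ol
Product: 4 triethyl{[(1R)-2-iodocyclohex-2-en-1-yl]oxy}silane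
Conditions: Et3SiCl, imidazole, CH2Cl2, 0 °C
Reagents that add atoms: chlorotriethylsilane, CC[Si](Cl)(CC)CC
Why: Silylation of the secondary allylic alcohol; the triethylsilyl ether is chosen because it can later be removed by mild acid without touching a triisopropylsilyl ether.

Step 4
Reactants: 4 triethyl{[(1R)-2-iodocyclohex-2-en-1-yl]oxy}silane; 5 tributyl(ethenyl)stannane
Product: 6 {[(1R)-2-ethenylcyclohex-2-en-1-yl]oxy}triethylsilane
Conditions: Pd(PPh3)4 (5 mol %), CuI (10 mol %), DMF, 50 °C
Reagents that add atoms: none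
Why: Stille cross-coupling of the alkenyl iodide with the vinylstannane should give the semicyclic diene (C7=C6–C5=C10) without touching the C4 stereocentre.

Step 5
Reactants: 6 {[(1R)-2-ethenylcyclohex-2-en-1-yl]oxy}triethylsilane; 7 (E)-2-methylbut-2-enal
Product: 8 (1R,2S,5R,8aR)-1,2-dimethyl-5-[(triethylsilyl)oxy]-1,2,3,5,6,7,8,8a-octahydronaphthalene-1-carbaldehyde
Conditions: B(C6F5)3 (10 mol %), CH2Cl2, −40 → −20 °C
Reagents that add atoms: none
Why: Lewis acid-catalysed Diels–Alder reaction in which the unsubstituted diene terminus C7 bonds to the enal β-carbon C8 and the ring carbon C10 to C9, the dienophile approaching the face opposite the pseudoaxial C4 silyloxy group through the formyl-exo arrangement that α-methyl enals and the bulky borane favour; this should set C10–H cis to C11, while the E geometry of 7 fixes the C8 and C9 methyl groups cis to each other.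

Step 6
Reactants: 8 (1R,2S,5R,8aR)-1,2-dimethyl-5-[(triethylsilyl)oxy]-1,2,3,5,6,7,8,8a-octahydronaphthalene-1-carbaldehyde
Product: 9 {(1R,2S,5R,8aS)-1,2-dimethyl-5-[(triethylsilyl)oxy]-1,2,3,5,6,7,8,8a-octahydronaphthalen-1-yl}methanol
Conditions: NaBH4, MeOH, 0 °C
Reagents that add atoms: none
Why: Borohydride reduction of the non-enolisable neopentyl aldehyde to the C11 alcohol; no stereocentre is affected.

Step 7
Reactants: 9 {(1R,2S,5R,8aS)-1,2-dimethyl-5-[(triethylsilyl)oxy]-1,2,3,5,6,7,8,8a-octahydronaphthalen-1-yl}methanol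
Product: 10 ({(1R,2S,5R,8aS)-1,2-dimethyl-5-[(triethylsilyl)oxy]-1,2,3,5,6,7,8,8a-octahydronaphthalen-1-yl}methoxy)tri(propan-2-yl)silane
Conditions: iPr3SiOTf, 2,6-lutidine, CH2Cl2, 0 °C
Reagents that add atoms: triisopropylsilyl trifluoromethanesulfonate, CC(C)[Si](OS(=O)(=O)C(F)(F)F)(C(C)C)C(C)C
Why: Silylation of the hindered primary alcohol with the silyl triflate; the triisopropylsilyl ether should survive the dissolving-metal, strong-base and organometallic steps that follow.

Step 8
Reactants: 10 ({(1R,2S,5R,8aS)-1,2-dimethyl-5-[(triethylsilyl)oxy]-1,2,3,5,6,7,8,8a-octahydronaphthalen-1-yl}methoxy)tri(propan-2-yl)silane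
Product: 11 (1R,4aS,5R,6S)-5,6-dimethyl-5-({[tri(propan-2-yl)silyl]oxy}methyl)-1,2,3,4,4a,5,6,7-octahydronaphthalen-1-ol
Conditions: pyridinium p-toluenesulfonate (cat.), MeOH, rt
Reagents that add atoms: none
Why: Acid-catalysed methanolysis should cleave the triethylsilyl ether selectively, the much bulkier triisopropylsilyl ether being far slower under these conditions.

Step 9
Reactants: 11 (1R,4aS,5R,6S)-5,6-dimethyl-5-({[tri(propan-2-yl)silyl]oxy}methyl)-1,2,3,4,4a,5,6,7-octahydronaphthalen-1-ol
Product: 12 (4aS,5R,6S)-5,6-dimethyl-5-({[tri(propan-2-yl)silyl]oxy}methyl)-3,4,4a,5,6,7-hexahydronaphthalen-1(2H)-one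
Conditions: Dess–Martin periodinane, CH2Cl2, rt
Reagents that add atoms: none
Why: Dess–Martin oxidation of the allylic alcohol gives the conjugated C4 enone (C5=C6) and removes the auxiliary C4 stereocentre; C10–H is not acidic in this enone.

Step 10
Reactants: 12 (4aS,5R,6S)-5,6-dimethyl-5-({[tri(propan-2-yl)silyl]oxy}methyl)-3,4,4a,5,6,7-hexahydronaphthalen-1(2H)-one
Product: 14 (4aS,5R,6S,8aR)-5,6,8a-trimethyl-5-({[tri(propan-2-yl)silyl]oxy}methyl)octahydronaphthalen-1(2H)-one, via lithium enolate 13 (not isolated)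
Conditions: Li (2.2 equiv), t-BuOH (1.0 equiv), NH3(l)/THF, −78 °C; then MeI, −78 → −33 °C
Reagents that add atoms: iodomethane, CI
Why: Reductive alkylation of an enone (dissolving-metal reduction, then enolate C-alkylation): two electrons and one proton (delivered to C6) give the C4–C5 enolate 13 regiospecifically, and MeI should attack C5 on the face cis to C10–H, which is axial with respect to ring A, equatorial with respect to ring B and remote from the axial C9 methyl group, so the C5 methyl group and the cis ring fusion are set together.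

Step 11
Reactants: 14 (4aS,5R,6S,8aR)-5,6,8a-trimethyl-5-({[tri(propan-2-yl)silyl]oxy}methyl)octahydronaphthalen-1(2H)-one
Product: 15 (4aS,5R,6S,8aR)-5,6,8a-trimethyl-5-({[tri(propan-2-yl)silyl]oxy}methyl)-3,4,4a,5,6,7,8,8a-octahydronaphthalen-1-yl trifluoromethanesulfonate
Conditions: KN(SiMe3)2, THF, −78 °C; then PhNTf2, −78 → 0 °C
Reagents that add atoms: N-phenylbis(trifluoromethanesulfonimide), O=S(=O)(N(c1ccccc1)S(=O)(=O)C(F)(F)F)C(F)(F)F
Why: Enol triflate formation; the ketone can enolise only toward C3 because C5 is quaternary, so a single C3=C4 enol triflate should result.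

Step 12
Reactants: 15 (4aS,5R,6S,8aR)-5,6,8a-trimethyl-5-({[tri(propan-2-yl)silyl]oxy}methyl)-3,4,4a,5,6,7,8,8a-octahydronaphthalen-1-yl trifluoromethanesulfonate
Product: 16 tri(propan-2-yl){[(1R,2S,4aR,8aR)-1,2,4a,5-tetramethyl-1,2,3,4,4a,7,8,8a-octahydronaphthalen-1-yl]methoxy}silane
Conditions: MeMgBr, Fe(acac)3 (5 mol %), THF/NMP, −30 → 0 °C
Reagents that add atoms: methylmagnesium bromide, C[Mg]Br
Why: Iron-catalysed Kumada-type cross-coupling of the alkenyl triflate with the methyl Grignard reagent installs the C4 methyl group with the C3=C4 double bond fixed in place.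

Step 13
Reactants: 16 tri(propan-2-yl){[(1R,2S,4aR,8aR)-1,2,4a,5-tetramethyl-1,2,3,4,4a,7,8,8a-octahydronaphthalen-1-yl]methoxy}silane
Product: 17 [(1R,2S,4aR,8aR)-1,2,4a,5-tetramethyl-1,2,3,4,4a,7,8,8a-octahydronaphthalen-1-yl]methanol
Conditions: Bu4NF, THF, 50 °C
Reagents that add atoms: none
Why: Fluoride-mediated desilylation frees the C11 alcohol under non-acidic conditions that spare the trisubstituted alkene.

Step 14
Reactants: 17 [(1R,2S,4aR,8aR)-1,2,4a,5-tetramethyl-1,2,3,4,4a,7,8,8a-octahydronaphthalen-1-yl]methanol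
Product: 18 (1R,2S,4aR,8aR)-1-(iodomethyl)-1,2,4a,5-tetramethyl-1,2,3,4,4a,7,8,8a-octahydronaphthalene
Conditions: I2, PPh3, imidazole, toluene, 90 °C
Reagents that add atoms: iodine, II
Why: Appel-type iodination: iodide displaces the alkoxyphosphonium group at the neopentyl carbon by SN2 substitution on heating, with no carbocation and therefore no skeletal rearrangement.

Step 15
Reactants: 18 (1R,2S,4aR,8aR)-1-(iodomethyl)-1,2,4a,5-tetramethyl-1,2,3,4,4a,7,8,8a-octahydronaphthalene; 19 diisopropyl squarate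
Product: 22 3-(DecCH2)-4-(propan-2-yloxy)cyclobut-3-ene-1,2-dione, via neopentyllithium 20 (not isolated), via lithium alkoxide adduct 21 (not isolated)
Conditions: t-BuLi (2.1 equiv), Et2O/pentane, −78 °C; cannulated into 19, THF, −78 °C; (CF3CO)2O, −78 → 0 °C; aq NH4Cl
Reagents that add atoms: water, O
Why: Iodine–lithium exchange gives the neopentyllithium, which adds 1,2 to one squarate carbonyl; trifluoroacetylation of the alkoxide, ionisation and hydrolysis of the resulting oxocarbenium ion expel propan-2-ol and give the 3-alkyl-4-alkoxycyclobutenedione (the standard squarate-to-cyclobutenedione sequence).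

Step 16
Reactants: 22 3-(DecCH2)-4-(propan-2-yloxy)cyclobut-3-ene-1,2-dione; 23 ethynyltrimethylsilane
Product: 25 2-(DecCH2)-4-hydroxy-3-(propan-2-yloxy)-4-[(trimethylsilyl)ethynyl]cyclobut-2-en-1-one, via lithium trimethylsilylacetylide 24 (not isolated)
Conditions: n-BuLi, THF, −78 °C; then 22, −78 °C; aq NH4Cl at −78 °C
Reagents that add atoms: none
Why: 1,2-Addition of the acetylide to the ketone-like carbonyl next to the isopropoxy-bearing carbon, the other carbonyl being deactivated as a vinylogous ester; the new carbinol centre forms as a mixture of epimers that is of no consequence.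

Step 17
Reactants: 25 2-(DecCH2)-4-hydroxy-3-(propan-2-yloxy)-4-[(trimethylsilyl)ethynyl]cyclobut-2-en-1-one
Product: 27 2-(DecCH2)-3-(propan-2-yloxy)-6-(trimethylsilyl)cyclohexa-2,5-diene-1,4-dione, via enynylketene 26 (not isolated)
Conditions: degassed toluene (0.01 M), 110 °C
Reagents that add atoms: none
Why: Heating opens the cyclobutenone by a thermally allowed conrotatory 4π electrocyclic ring opening (cleavage of the C(=O)–C(OH) bond) in which the donor hydroxyl rotates outward and the silylethynyl group inward, giving the (Z)-enynylketene 26 with the alkyne held next to the ketene. The ketene carbon (future C6') then bonds to the silyl-bearing alkyne carbon (future C5'), closing the six-membered carbocycle through the distal alkyne carbon as a phenoxyl/σ-aryl 1,4-diradical, and transfer of the hydroxyl hydrogen to the radical centre C4' should deliver the 1,4-benzoquinone. This is the Moore cyclisation of 4-alkynyl-4-hydroxycyclobutenones, the closest precedent being the same ring expansion of squarate-derived alkoxycyclobutenones that carry silylethynyl groups. No stereocentre is created and the carbinol centre of 25 is destroyed, so both epimers converge. The step needs six- over five-membered closure, which the silyl substituent secures because it gives no benzylic-type stabilisation to the exocyclic vinyl radical of the five-ring pathway, and it needs the alkynyl group inward, which the outward preference of the hydroxyl donor secures; the positions of C1', the isopropoxy group, both carbonyl oxygens and silicon are already fixed by the connectivity of 25. High dilution suppresses ketene oligomerisation, and the remote, hindered C3=C4 alkene of the decalin is not expected to intercept the ketene.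

Step 18
Reactants: 27 2-(DecCH2)-3-(propan-2-yloxy)-6-(trimethylsilyl)cyclohexa-2,5-diene-1,4-dione
Product: 29 2-(DecCH2)-4-methoxy-3-(propan-2-yloxy)-6-(trimethylsilyl)phenol, via hydroquinone 28 (not isolated)
Conditions: Na2S2O4, THF/H2O, rt; then K2CO3, MeI (1.1 equiv), acetone, rt, under argon
Reagents that add atoms: iodomethane, CI
Why: Dithionite reduction of the quinone followed by Williamson etherification under steric control: the C3' hydroxyl (between the isopropoxy group and C4'–H) should be methylated, while the C6' hydroxyl, buried between the trimethylsilyl group and the neopentyl-type C11, stays free for the oxazole.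

Step 19
Reactants: 29 2-(DecCH2)-4-methoxy-3-(propan-2-yloxy)-6-(trimethylsilyl)phenol
Product: 30 2-(DecCH2)-6-iodo-4-methoxy-3-(propan-2-yloxy)phenol
Conditions: N-iodosuccinimide, MeCN, 0 °C
Reagents that add atoms: N-iodosuccinimide, O=C1CCC(=O)N1I
Why: Ipso-iododesilylation (electrophilic aromatic substitution at the silicon-bearing carbon): C5' is activated by the ortho hydroxyl, the para isopropoxy group and the β-silicon effect, so iodine should replace silicon there and leave C4'–H untouched.

Step 20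
Reactants: 30 2-(DecCH2)-6-iodo-4-methoxy-3-(propan-2-yloxy)phenol; 31 acetamide
Product: 32 N-[3-(DecCH2)-2-hydroxy-5-methoxy-4-(propan-2-yloxy)phenyl]acetamide
Conditions: CuI (10 mol %), N,N′-dimethylethane-1,2-diamine (20 mol %), K3PO4, 1,4-dioxane, 100 °C
Reagents that add atoms: none
Why: Goldberg-type CuI/diamine-catalysed N-arylation of acetamide by the aryl iodide places nitrogen on C5', next to the free C6' hydroxyl, which is too hindered to compete as an O-nucleophile.

Step 21
Reactants: 32 N-[3-(DecCH2)-2-hydroxy-5-methoxy-4-(propan-2-yloxy)phenyl]acetamide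
Product: 33 7-(DecCH2)-5-methoxy-2-methyl-6-(propan-2-yloxy)-1,3-benzoxazole
Conditions: PPh3, diisopropyl azodicarboxylate, THF, 0 °C → rt
Reagents that add atoms: none
Why: Mitsunobu-type cyclodehydration of the 2-hydroxyanilide (phosphonium activation of the amide oxygen, attack of the phenol oxygen on the imidate carbon) closes the oxazole under neutral conditions that spare the acid-sensitive trisubstituted alkene.

Step 22
Reactants: 33 7-(DecCH2)-5-methoxy-2-methyl-6-(propan-2-yloxy)-1,3-benzoxazole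
Product: 34 7-(DecCH2)-5-methoxy-2-methyl-1,3-benzoxazol-6-ol (CNP0149771.1)
Conditions: BCl3, CH2Cl2, −78 → −40 °C; then MeOH, aq NaHCO3
Reagents that add atoms: none
Why: Lewis acid dealkylation: BCl3 should cleave the secondary isopropyl aryl ether (loss of 2-chloropropane) much faster than the methyl ether at low temperature, freeing C2'–OH without acid at a temperature that would disturb the alkene.

**Compound list**

1 | cyclohex-2-en-1-one | O=C1C=CCCC1 | starting material
2 | 2-iodocyclohex-2-en-1-one | O=C1CCCC=C1I | intermediate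
3 | (1R)-2-iodocyclohex-2-en-1-ol | O[C@@H]1CCCC=C1I | intermediate
4 | triethyl{[(1R)-2-iodocyclohex-2-en-1-yl]oxy}silane | CC[Si](CC)(CC)O[C@@H]1CCCC=C1I | intermediate
5 | tributyl(ethenyl)stannane | C=C[Sn](CCCC)(CCCC)CCCC | starting material
6 | {[(1R)-2-ethenylcyclohex-2-en-1-yl]oxy}triethylsilane | CC[Si](CC)(CC)O[C@@H]1CCCC=C1C=C | intermediate
7 | (E)-2-methylbut-2-enal (tiglaldehyde) | C/C=C(\C)C=O | starting material
8 | (1R,2S,5R,8aR)-1,2-dimethyl-5-[(triethylsilyl)oxy]-1,2,3,5,6,7,8,8a-octahydronaphthalene-1-carbaldehyde | O=C[C@]1(C)[C@@H](C)CC=C2[C@H](O[Si](CC)(CC)CC)CCC[C@@H]12 | intermediate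
9 | {(1R,2S,5R,8aS)-1,2-dimethyl-5-[(triethylsilyl)oxy]-1,2,3,5,6,7,8,8a-octahydronaphthalen-1-yl}methanol | OC[C@]1(C)[C@@H](C)CC=C2[C@H](O[Si](CC)(CC)CC)CCC[C@@H]12 | intermediate
10 | ({(1R,2S,5R,8aS)-1,2-dimethyl-5-[(triethylsilyl)oxy]-1,2,3,5,6,7,8,8a-octahydronaphthalen-1-yl}methoxy)tri(propan-2-yl)silane | CC(C)[Si](OC[C@]1(C)[C@@H](C)CC=C2[C@H](O[Si](CC)(CC)CC)CCC[C@@H]12)(C(C)C)C(C)C | intermediate
11 | (1R,4aS,5R,6S)-5,6-dimethyl-5-({[tri(propan-2-yl)silyl]oxy}methyl)-1,2,3,4,4a,5,6,7-octahydronaphthalen-1-ol | CC(C)[Si](OC[C@]1(C)[C@@H](C)CC=C2[C@H](O)CCC[C@@H]12)(C(C)C)C(C)C | intermediate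
12 | (4aS,5R,6S)-5,6-dimethyl-5-({[tri(propan-2-yl)silyl]oxy}methyl)-3,4,4a,5,6,7-hexahydronaphthalen-1(2H)-one | CC(C)[Si](OC[C@]1(C)[C@@H](C)CC=C2C(=O)CCC[C@@H]12)(C(C)C)C(C)C | intermediate
13 | lithium (4aS,5R,6S)-5,6-dimethyl-5-({[tri(propan-2-yl)silyl]oxy}methyl)-2,3,4,4a,5,6,7,8-octahydronaphthalen-1-olate (formed in the flask) | CC(C)[Si](OC[C@]1(C)[C@@H](C)CCC2=C(O[Li])CCC[C@@H]12)(C(C)C)C(C)C | intermediate
14 | (4aS,5R,6S,8aR)-5,6,8a-trimethyl-5-({[tri(propan-2-yl)silyl]oxy}methyl)octahydronaphthalen-1(2H)-one | CC(C)[Si](OC[C@]1(C)[C@@H](C)CC[C@@]2(C)C(=O)CCC[C@@H]12)(C(C)C)C(C)C | intermediate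
15 | (4aS,5R,6S,8aR)-5,6,8a-trimethyl-5-({[tri(propan-2-yl)silyl]oxy}methyl)-3,4,4a,5,6,7,8,8a-octahydronaphthalen-1-yl trifluoromethanesulfonate | CC(C)[Si](OC[C@]1(C)[C@@H](C)CC[C@@]2(C)C(OS(=O)(=O)C(F)(F)F)=CCC[C@@H]12)(C(C)C)C(C)C | intermediate
16 | tri(propan-2-yl){[(1R,2S,4aR,8aR)-1,2,4a,5-tetramethyl-1,2,3,4,4a,7,8,8a-octahydronaphthalen-1-yl]methoxy}silane | CC(C)[Si](OC[C@]1(C)[C@@H](C)CC[C@@]2(C)C(C)=CCC[C@@H]12)(C(C)C)C(C)C | intermediate
17 | [(1R,2S,4aR,8aR)-1,2,4a,5-tetramethyl-1,2,3,4,4a,7,8,8a-octahydronaphthalen-1-yl]methanol | OC[C@]1(C)[C@@H](C)CC[C@@]2(C)C(C)=CCC[C@@H]12 | intermediate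
18 | (1R,2S,4aR,8aR)-1-(iodomethyl)-1,2,4a,5-tetramethyl-1,2,3,4,4a,7,8,8a-octahydronaphthalene | IC[C@]1(C)[C@@H](C)CC[C@@]2(C)C(C)=CCC[C@@H]12 | intermediate
19 | diisopropyl squarate, 3,4-di(propan-2-yloxy)cyclobut-3-ene-1,2-dione | CC(C)OC1=C(OC(C)C)C(=O)C1=O | starting material
20 | C11 neopentyllithium of the decalin (formed in the flask) | [Li]C[C@]1(C)[C@@H](C)CC[C@@]2(C)C(C)=CCC[C@@H]12 | intermediate
21 | lithium alkoxide of 4-(DecCH2)-4-hydroxy-2,3-di(propan-2-yloxy)cyclobut-2-en-1-one (formed in the flask; carbinol centre unassigned) | CC(C)OC1=C(OC(C)C)C(O[Li])(C[C@]2(C)[C@@H](C)CC[C@@]3(C)C(C)=CCC[C@@H]23)C1=O | intermediate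
22 | 3-{[(1R,2S,4aR,8aS)-1,2,4a,5-tetramethyl-1,2,3,4,4a,7,8,8a-octahydronaphthalen-1-yl]methyl}-4-(propan-2-yloxy)cyclobut-3-ene-1,2-dione | CC(C)OC1=C(C[C@]2(C)[C@@H](C)CC[C@@]3(C)C(C)=CCC[C@@H]23)C(=O)C1=O | intermediate
23 | ethynyltrimethylsilane | C#C[Si](C)(C)C | starting material
24 | lithium (trimethylsilyl)acetylide (formed in the flask) | [Li]C#C[Si](C)(C)C | intermediate
25 | 2-(DecCH2)-4-hydroxy-3-(propan-2-yloxy)-4-[(trimethylsilyl)ethynyl]cyclobut-2-en-1-one (both carbinol epimers) | CC(C)OC1=C(C[C@]2(C)[C@@H](C)CC[C@@]3(C)C(C)=CCC[C@@H]23)C(=O)C1(O)C#C[Si](C)(C)C | intermediate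
26 | (3Z)-2-(DecCH2)-4-hydroxy-3-(propan-2-yloxy)-6-(trimethylsilyl)hexa-1,3-dien-5-yn-1-one, the enynylketene (formed in the flask) | CC(C)O/C(C(C[C@]2(C)[C@@H](C)CC[C@@]3(C)C(C)=CCC[C@@H]23)=C=O)=C(\O)C#C[Si](C)(C)C | intermediate
27 | 2-(DecCH2)-3-(propan-2-yloxy)-6-(trimethylsilyl)cyclohexa-2,5-diene-1,4-dione | CC(C)OC1=C(C[C@]2(C)[C@@H](C)CC[C@@]3(C)C(C)=CCC[C@@H]23)C(=O)C([Si](C)(C)C)=CC1=O | intermediate
28 | 2-(DecCH2)-3-(propan-2-yloxy)-6-(trimethylsilyl)benzene-1,4-diol (formed in the flask) | CC(C)Oc1c(C[C@]2(C)[C@@H](C)CC[C@@]3(C)C(C)=CCC[C@@H]23)c(O)c([Si](C)(C)C)cc1O | intermediate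
29 | 2-(DecCH2)-4-methoxy-3-(propan-2-yloxy)-6-(trimethylsilyl)phenol | CC(C)Oc1c(C[C@]2(C)[C@@H](C)CC[C@@]3(C)C(C)=CCC[C@@H]23)c(O)c([Si](C)(C)C)cc1OC | intermediate
30 | 2-(DecCH2)-6-iodo-4-methoxy-3-(propan-2-yloxy)phenol | CC(C)Oc1c(C[C@]2(C)[C@@H](C)CC[C@@]3(C)C(C)=CCC[C@@H]23)c(O)c(I)cc1OC | intermediate
31 | acetamide | CC(N)=O | starting material
32 | N-[3-(DecCH2)-2-hydroxy-5-methoxy-4-(propan-2-yloxy)phenyl]acetamide | CC(=O)Nc1cc(OC)c(OC(C)C)c(C[C@]2(C)[C@@H](C)CC[C@@]3(C)C(C)=CCC[C@@H]23)c1O | intermediate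
33 | 7-(DecCH2)-5-methoxy-2-methyl-6-(propan-2-yloxy)-1,3-benzoxazole | COc1cc2nc(C)oc2c(C[C@]2(C)[C@@H](C)CC[C@@]3(C)C(C)=CCC[C@@H]23)c1OC(C)C | intermediate
34 | 5-methoxy-2-methyl-7-{[(1R,2S,4aR,8aS)-1,2,4a,5-tetramethyl-1,2,3,4,4a,7,8,8a-octahydronaphthalen-1-yl]methyl}-1,3-benzoxazol-6-ol (CNP0149771.1) | COc1cc2nc(C)oc2c(C[C@]2(C)[C@@H](C)CC[C@@]3(C)C(C)=CCC[C@@H]23)c1O | target

**Step count and risk**

Total step count: 22. Longest linear sequence: 22 steps, from cyclohex-2-en-1-one (1) to 34.

Steps most likely to fail: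

1. Step 5 (Diels–Alder reaction). What may go wrong: erosion of the formyl-exo preference (which would give the C8/C9-epimeric series relative to C10), incomplete facial discrimination by the silyloxy group, or Lewis acid-induced ionisation of the allylic silyl ether. The fallback sets out from 2 and returns at 12, taking stereocontrol from a chiral catalyst instead of the C4 centre. Ketalisation of 2 (ethane-1,2-diol, cat. pyridinium p-toluenesulfonate, benzene, removal of water) would give 6-iodo-1,4-dioxaspiro[4.5]dec-6-ene F1. Stille coupling with 5 as in step 4 would give the achiral diene 6-ethenyl-1,4-dioxaspiro[4.5]dec-6-ene F2. Enantioselective exo Diels–Alder reaction with 7 would use the triflimide-activated oxazaborolidine (R)-3,3-diphenyl-1-(2-methylphenyl)tetrahydro-1H,3H-pyrrolo[1,2-c][1,3,2]oxazaborole with HNTf2 (or its antipode, whichever exposes the enal face that leads to 9R) in CH2Cl2 at −78 °C, giving the ketal aldehyde F3. NaBH4 reduction would give the ketal alcohol F4 and silylation with iPr3SiOTf the ketal silyl ether F5. Aqueous HCl in THF would then unmask the carbonyl and leave the conjugated enone 12. Steps 8 and 9 fall away.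

2. Step 17 (Moore cyclisation). What may go wrong: closure of the ketene onto the proximal alkyne carbon (five-membered alkylidenecyclopentenedione pathway), inward rotation of the hydroxyl with lactonisation to a furanone, or oligomerisation of the ketene. The fallback sets out from 22 and returns at 30, replacing the diradical closure by a 6π electrocyclisation of a dienylketene. Vinylmagnesium bromide (CH2=CHMgBr, THF, −78 °C) should add to the same carbonyl of 22 to give 2-(DecCH2)-4-ethenyl-4-hydroxy-3-(propan-2-yloxy)cyclobut-2-en-1-one F6. O-Methylation (MeI, Ag2O, K2CO3, MeCN) would give the methyl ether 2-(DecCH2)-4-ethenyl-4-methoxy-3-(propan-2-yloxy)cyclobut-2-en-1-one F7. Thermolysis in toluene at 110 °C (ring opening, electrocyclic closure, tautomerisation) should give 2-(DecCH2)-4-methoxy-3-(propan-2-yloxy)phenol F8, in which C3'–OMe and C6'–OH are already differentiated and C5' carries hydrogen. N-Iodosuccinimide would then iodinate ortho to the free hydroxyl and para to the isopropoxy group, at C5', to give 30. Steps 16 to 19 are replaced.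

3. Step 20 (amidation). What may go wrong: sequestration of copper by the ortho-phenoxide, reductive loss of iodine, or oxidation of the electron-rich phenol at 100 °C. The fallback sets out from 30 and returns at 33, bringing in nitrogen as azide and closing the oxazole by orthoester condensation. CuI (10 mol %), sodium L-ascorbate (NaC6H7O6), N,N′-dimethylethane-1,2-diamine and NaN3 in EtOH/H2O at 80 °C should give 6-azido-2-(DecCH2)-4-methoxy-3-(propan-2-yloxy)phenol F9, which is reduced in the same flask to 6-amino-2-(DecCH2)-4-methoxy-3-(propan-2-yloxy)phenol F10. Condensation of the crude aminophenol with triethyl orthoacetate (cat. pyridinium p-toluenesulfonate, toluene, 80 °C) would give the benzoxazole 33. Steps 20 and 21 are replaced.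

**Further compounds**

F1 | step 5 | 6-iodo-1,4-dioxaspiro[4.5]dec-6-ene | IC1=CCCCC12OCCO2
F2 | step 5 | 6-ethenyl-1,4-dioxaspiro[4.5]dec-6-ene | C=CC1=CCCCC12OCCO2
F3 | step 5 | ketal aldehyde (8 with C4 as the 1,3-dioxolane in place of C4–OSiEt3) | O=C[C@]1(C)[C@@H](C)CC=C2C3(OCCO3)CCC[C@@H]12
F4 | step 5 | ketal alcohol (9 with C4 as the 1,3-dioxolane) | OC[C@]1(C)[C@@H](C)CC=C2C3(OCCO3)CCC[C@@H]12
F5 | step 5 | ketal silyl ether (10 with C4 as the 1,3-dioxolane) | CC(C)[Si](OC[C@]1(C)[C@@H](C)CC=C2C3(OCCO3)CCC[C@@H]12)(C(C)C)C(C)C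
F6 | step 17 | 2-(DecCH2)-4-ethenyl-4-hydroxy-3-(propan-2-yloxy)cyclobut-2-en-1-one | CC(C)OC1=C(C[C@]2(C)[C@@H](C)CC[C@@]3(C)C(C)=CCC[C@@H]23)C(=O)C1(O)C=C
F7 | step 17 | 2-(DecCH2)-4-ethenyl-4-methoxy-3-(propan-2-yloxy)cyclobut-2-en-1-one | CC(C)OC1=C(C[C@]2(C)[C@@H](C)CC[C@@]3(C)C(C)=CCC[C@@H]23)C(=O)C1(OC)C=C
F8 | step 17 | 2-(DecCH2)-4-methoxy-3-(propan-2-yloxy)phenol | CC(C)Oc1c(C[C@]2(C)[C@@H](C)CC[C@@]3(C)C(C)=CCC[C@@H]23)c(O)ccc1OC
F9 | step 20 | 6-azido-2-(DecCH2)-4-methoxy-3-(propan-2-yloxy)phenol | [N-]=[N+]=Nc1cc(OC)c(OC(C)C)c(C[C@]2(C)[C@@H](C)CC[C@@]3(C)C(C)=CCC[C@@H]23)c1O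
F10 | step 20 | 6-amino-2-(DecCH2)-4-methoxy-3-(propan-2-yloxy)phenol | Nc1cc(OC)c(OC(C)C)c(C[C@]2(C)[C@@H](C)CC[C@@]3(C)C(C)=CCC[C@@H]23)c1O
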